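**Retrosynthetic overview**
1. Target 27 ← hydrogenolysis of nine benzyl ethers ← reagent-controlled hydroboration–oxidation of the upper flav-2-ene 24, which sets C2 and C3 (2,3-trans) together.
2. Key disconnection: ring C of the upper flavan is closed by a one-pot formal [3+3] annulation that makes C3–C4 and O1–C8a from the ring-B methyl ketone 18 and the ring-A 2-bromobenzyl bromide 22.
3. Enabling feature: in ring A the benzylic carbon C4 and the oxygen-bearing carbon C8a are ortho neighbours through C4a. A CH2Br group beside an aryl bromide is therefore a C4/C8a 1,3-bis-electrophile that matches the O1–C2=C3 enolate of the aryl ketone; C2 and C3 stay at the enol-ether level until step 19.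
4. Ketone 18 ← Ullmann diaryl ether union of the hindered phenol 17 with the 7-bromo lower flavan 14; 14 ← the same annulation (7 + 5), hydroboration, then C3 inversion (oxidation, LiBH(s-Bu)3) to the 2,3-cis series.
5. Ring order: lower ring C (step 6) → diaryl ether (step 14) → upper ring C (step 18); rings A and B of both halves are bought as benzenes.

Key step: step 18

Remark: the SMILES is read as (2R,3S), 2,3-trans, for the upper flavan (the one whose ring B carries the aryl ether) and (2R,3R), 2,3-cis, for the lower flavan; the facial sense of IpcBH2 made from (+)-α-pinene is assumed to follow that known for 1-arylcycloalkenes and should be confirmed on compound 9.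

**Route**

Step 1
Reactants: 1 3,5-dibromophenol
Product: 2 2,4-dibromo-6-hydroxybenzaldehyde
Conditions: MgCl2, Et3N, paraformaldehyde, MeCN, reflux; then aq HCl
Reagents that add atoms: paraformaldehyde (formaldehyde), C=O
Why: Magnesium-phenoxide-directed ortho-formylation delivers formaldehyde only ortho to the hydroxyl, and the two ortho positions of 1 are equivalent, so one aldehyde should form.

Step 2
Reactants: 2 2,4-dibromo-6-hydroxybenzaldehyde
Product: 3 2-(benzyloxy)-4,6-dibromobenzaldehyde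
Conditions: BnBr, K2CO3, DMF, 40 °C
Reagents that add atoms: benzyl bromide, BrCc1ccccc1
Why: Williamson ether synthesis on the only phenol present.

Step 3
Reactants: 3 2-(benzyloxy)-4,6-dibromobenzaldehyde
Product: 4 [2-(benzyloxy)-4,6-dibromophenyl]methanol
Conditions: NaBH4, THF/MeOH, 0 °C
Reagents that add atoms: none
Why: Hydride reduction of the aldehyde; aryl bromides and the benzyl ether are inert to NaBH4.

Step 4
Reactants: 4 [2-(benzyloxy)-4,6-dibromophenyl]methanol
Product: 5 1-(benzyloxy)-3,5-dibromo-2-(bromomethyl)benzene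
Conditions: PBr3, Et2O, 0 °C
Reagents that add atoms: phosphorus tribromide, BrP(Br)Br
Why: Bromide displacement on the phosphite ester of a primary benzylic alcohol (alcohol to bromide with PBr3).

Step 5
Reactants: 6 1-(3,4,5-trihydroxyphenyl)ethan-1-one
Product: 7 1-[3,4,5-tris(benzyloxy)phenyl]ethan-1-one
Conditions: BnBr (3.5 equiv), K2CO3, DMF, 60 °C
Reagents that add atoms: benzyl bromide, BrCc1ccccc1
Why: Exhaustive Williamson benzylation of the three phenols.

Step 6
Reactants: 7 1-[3,4,5-tris(benzyloxy)phenyl]ethan-1-one; 5 1-(benzyloxy)-3,5-dibromo-2-(bromomethyl)benzene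
Product: 9 5-(benzyloxy)-7-bromo-2-[3,4,5-tris(benzyloxy)phenyl]-4H-chromene, via open-chain ketone 8 (not isolated)
Conditions: LiN(SiMe3)2 (1.05 equiv), THF, −78 °C; 5, −78 → 0 °C; then CuI (10 mol %), 1,10-phenanthroline (20 mol %), Cs2CO3 (2 equiv), DMF, 100 °C (THF distilled off), one pot
Reagents that add atoms: none
Why: Proposed new method: the lithium enolate of 7 is C-benzylated by 5 (SN2 enolate alkylation) and ketone 8, re-enolised by Cs2CO3, should close by copper-catalysed intramolecular enolate O-arylation at the ortho bromide, since C-arylation would need a four-membered ring and the para bromide cannot be reached; the closest known reaction types are the copper-catalysed domino C-benzylation/O-arylation of 1,3-dicarbonyl compounds with 2-halobenzyl halides to 4H-chromenes and the intramolecular O-arylation of simple ketone enolates to benzofurans.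

Step 7
Reactants: 9 5-(benzyloxy)-7-bromo-2-[3,4,5-tris(benzyloxy)phenyl]-4H-chromene
Product: 11 (2R,3S)-5-(benzyloxy)-7-bromo-2-[3,4,5-tris(benzyloxy)phenyl]chroman-3-ol, via chromanyl(isopinocampheyl)borane 10 (not isolated)
Conditions: IpcBH2 (from (+)-α-pinene, pre-formed THF solution), THF, −25 → 0 °C; then NaOH, H2O2, 0 °C → rt
Reagents that add atoms: hydrogen peroxide, OO
Why: Asymmetric hydroboration–oxidation: H–B adds syn across C2=C3 with boron at C3 (β to the ring oxygen, away from the fully substituted C2), so the aryl group ends trans to the future OH, the alkene face is chosen by the chiral borane as for 1-arylcycloalkenes (expected 2R,3S), and C–B oxidation goes with retention.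

Step 8
Reactants: 11 (2R,3S)-5-(benzyloxy)-7-bromo-2-[3,4,5-tris(benzyloxy)phenyl]chroman-3-ol
Product: 12 (2R)-5-(benzyloxy)-7-bromo-2-[3,4,5-tris(benzyloxy)phenyl]chroman-3-one
Conditions: Dess–Martin periodinane, CH2Cl2, rt
Reagents that add atoms: none
Why: Dess–Martin oxidation of the secondary alcohol under near-neutral conditions, mild enough that the C2 stereocentre beside the new ketone should not enolise.

Step 9
Reactants: 12 (2R)-5-(benzyloxy)-7-bromo-2-[3,4,5-tris(benzyloxy)phenyl]chroman-3-one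
Product: 13 (2R,3R)-5-(benzyloxy)-7-bromo-2-[3,4,5-tris(benzyloxy)phenyl]chroman-3-ol
Conditions: LiBH(s-Bu)3 (L-Selectride), LiBr, THF, −78 °C; then H2O
Reagents that add atoms: none
Why: Substrate-controlled ketone reduction: the bulky hydride attacks C3 from the face away from the neighbouring 2-aryl group, giving the 3-OH cis to the aryl group (2R,3R), the usual crossing from the 2,3-trans to the 2,3-cis flavan-3-ol series.

Step 10
Reactants: 13 (2R,3R)-5-(benzyloxy)-7-bromo-2-[3,4,5-tris(benzyloxy)phenyl]chroman-3-ol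
Product: 14 (2R,3R)-3,5-bis(benzyloxy)-7-bromo-2-[3,4,5-tris(benzyloxy)phenyl]chromane
Conditions: NaH, BnBr, Bu4NI (cat.), DMF, 0 °C → rt
Reagents that add atoms: benzyl bromide, BrCc1ccccc1
Why: Williamson ether synthesis on the secondary alkoxide; no stereocentre is touched.

Step 11
Reactants: 6 1-(3,4,5-trihydroxyphenyl)ethan-1-one
Product: 15 1-[3,5-dihydroxy-4-(prop-2-en-1-yloxy)phenyl]ethan-1-one
Conditions: allyl bromide (1.0 equiv), KHCO3 (1.1 equiv), DMF, rt
Reagents that add atoms: allyl bromide, C=CCBr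
Why: Regioselective Williamson mono-alkylation: the 4-OH para to the acetyl group is the most acidic phenol, so a weak base should form and alkylate only that phenoxide.

Step 12
Reactants: 15 1-[3,5-dihydroxy-4-(prop-2-en-1-yloxy)phenyl]ethan-1-one
Product: 16 1-[3,5-bis(benzyloxy)-4-(prop-2-en-1-yloxy)phenyl]ethan-1-one
Conditions: BnBr (2.3 equiv), K2CO3, DMF, 50 °C
Reagents that add atoms: benzyl bromide, BrCc1ccccc1
Why: Williamson benzylation of the two remaining phenols.

Step 13
Reactants: 16 1-[3,5-bis(benzyloxy)-4-(prop-2-en-1-yloxy)phenyl]ethan-1-one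
Product: 17 1-[3,5-bis(benzyloxy)-4-hydroxyphenyl]ethan-1-one
Conditions: Pd(PPh3)4 (5 mol %), morpholine, THF, rt
Reagents that add atoms: none
Why: Tsuji–Trost deallylation: the π-allyl palladium complex formed from the aryl allyl ether is trapped by morpholine, and benzyl ethers are untouched.

Step 14
Reactants: 14 (2R,3R)-3,5-bis(benzyloxy)-7-bromo-2-[3,4,5-tris(benzyloxy)phenyl]chromane; 17 1-[3,5-bis(benzyloxy)-4-hydroxyphenyl]ethan-1-one
Product: 18 1-[3,5-bis(benzyloxy)-4-({(2R,3R)-3,5-bis(benzyloxy)-2-[3,4,5-tris(benzyloxy)phenyl]chroman-7-yl}oxy)phenyl]ethan-1-one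
Conditions: CuI (10 mol %), picolinic acid (20 mol %), K3PO4, DMSO, 90 °C
Reagents that add atoms: none
Why: Ullmann-type diaryl ether synthesis: the CuI/picolinic acid system suits di-ortho-substituted phenoxides, the unhindered bromide of 14 is the only halide present, and the stereocentres are remote.

Step 15
Reactants: 19 1,3-bis(benzyloxy)-5-bromobenzene
Product: 20 2,4-bis(benzyloxy)-6-bromobenzaldehyde
Conditions: POCl3, DMF, 0 → 70 °C; then H2O
Reagents that add atoms: N,N-dimethylformamide, CN(C)C=O; water, O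
Why: Vilsmeier–Haack formylation: the chloroiminium ion attacks the position para to one benzyloxy group and ortho to the other, which is less hindered than the position between the two benzyloxy groups.

Step 16
Reactants: 20 2,4-bis(benzyloxy)-6-bromobenzaldehyde
Product: 21 [2,4-bis(benzyloxy)-6-bromophenyl]methanol
Conditions: NaBH4, THF/MeOH, 0 °C
Reagents that add atoms: none
Why: Hydride reduction of the aldehyde.

Step 17
Reactants: 21 [2,4-bis(benzyloxy)-6-bromophenyl]methanol
Product: 22 1,5-bis(benzyloxy)-3-bromo-2-(bromomethyl)benzene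
Conditions: PBr3, Et2O, −10 °C; used at once without purification
Reagents that add atoms: phosphorus tribromide, BrP(Br)Br
Why: Alcohol-to-bromide conversion with PBr3; the electron-rich benzylic bromide is labile and is therefore made cold and used directly.

Step 18
Reactants: 18 1-[3,5-bis(benzyloxy)-4-({(2R,3R)-3,5-bis(benzyloxy)-2-[3,4,5-tris(benzyloxy)phenyl]chroman-7-yl}oxy)phenyl]ethan-1-one; 22 1,5-bis(benzyloxy)-3-bromo-2-(bromomethyl)benzene
Product: 24 5,7-bis(benzyloxy)-2-[3,5-bis(benzyloxy)-4-({(2R,3R)-3,5-bis(benzyloxy)-2-[3,4,5-tris(benzyloxy)phenyl]chroman-7-yl}oxy)phenyl]-4H-chromene, via open-chain ketone 23 (not isolated)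
Conditions: LiN(SiMe3)2 (1.05 equiv), THF, −78 °C; 22 (1.0 equiv), −78 → 0 °C; then CuI (10 mol %), 1,10-phenanthroline (20 mol %), Cs2CO3 (2 equiv), DMF, 100 °C (THF distilled off), one pot
Reagents that add atoms: none
Why: Proposed new method: LiN(SiMe3)2 turns ketone 18 into its lithium enolate, whose carbon (C3) displaces the benzylic bromide of 22 by SN2 (C3–C4 bond, ketone 23); after Cs2CO3 and CuI/1,10-phenanthroline are added, the re-formed enolate oxygen (O1) is arylated at the ortho C–Br carbon (C8a) by oxidative addition and C–O reductive elimination at copper. The closest known reaction types are the copper-catalysed domino C-benzylation/O-arylation of 1,3-dicarbonyl compounds with 2-halobenzyl halides to 4H-chromenes and the copper- or palladium-catalysed intramolecular O-arylation of simple ketone enolates to benzofurans; new here is a non-stabilised aryl methyl ketone enolate carried through both events in one pot. Ring C closes in the 6-exo mode at the aryl carbon (O1 onto C8a), the only cyclisation open to the enolate because C-arylation at C3 would need a four-membered ring. No stereocentre is formed: C2 and C3 are left sp2 on purpose and are set together, trans, in step 19. The step needs C- over O-alkylation and mono- over dialkylation, which the lithium counter-ion in THF at −78 °C and one equivalent of the very reactive 2,4-dialkoxybenzyl bromide should secure; the benzyl ethers, the diaryl ether and the lower flavan are inert to both stages.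

Step 19
Reactants: 24 5,7-bis(benzyloxy)-2-[3,5-bis(benzyloxy)-4-({(2R,3R)-3,5-bis(benzyloxy)-2-[3,4,5-tris(benzyloxy)phenyl]chroman-7-yl}oxy)phenyl]-4H-chromene
Product: 26 (2R,3S)-5,7-bis(benzyloxy)-2-[3,5-bis(benzyloxy)-4-({(2R,3R)-3,5-bis(benzyloxy)-2-[3,4,5-tris(benzyloxy)phenyl]chroman-7-yl}oxy)phenyl]chroman-3-ol, via chromanyl(isopinocampheyl)borane 25 (not isolated)
Conditions: IpcBH2 (from (+)-α-pinene, pre-formed THF solution), THF, −25 → 0 °C; then NaOH, H2O2, 0 °C → rt
Reagents that add atoms: hydrogen peroxide, OO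
Why: Asymmetric hydroboration–oxidation as in step 7: syn addition with boron at C3 gives the 2,3-trans relationship, the reagent (not the remote lower flavan) selects the face (expected 2R,3S), and any minor isomer is now a diastereomer that should be separable by chromatography.

Step 20
Reactants: 26 (2R,3S)-5,7-bis(benzyloxy)-2-[3,5-bis(benzyloxy)-4-({(2R,3R)-3,5-bis(benzyloxy)-2-[3,4,5-tris(benzyloxy)phenyl]chroman-7-yl}oxy)phenyl]chroman-3-ol
Product: 27 (2R,3S)-2-[3,5-dihydroxy-4-({(2R,3R)-3,5-dihydroxy-2-(3,4,5-trihydroxyphenyl)chroman-7-yl}oxy)phenyl]chromane-3,5,7-triol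
Conditions: H2 (1 atm), Pd(OH)2/C, THF/MeOH, rt; work-up under argon
Reagents that add atoms: none
Why: Hydrogenolysis of the nine benzyl ethers over Pd(OH)2/C in a neutral medium, under which the benzylic C2–O1 bonds of flavan-3-ols and the diaryl ether normally survive.

**Compound list**
1 | 3,5-dibromophenol | Oc1cc(Br)cc(Br)c1 | starting material
2 | 2,4-dibromo-6-hydroxybenzaldehyde | O=Cc1c(O)cc(Br)cc1Br | intermediate
3 | 2-(benzyloxy)-4,6-dibromobenzaldehyde | O=Cc1c(OCc2ccccc2)cc(Br)cc1Br | intermediate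
4 | [2-(benzyloxy)-4,6-dibromophenyl]methanol | OCc1c(OCc2ccccc2)cc(Br)cc1Br | intermediate
5 | 1-(benzyloxy)-3,5-dibromo-2-(bromomethyl)benzene | BrCc1c(OCc2ccccc2)cc(Br)cc1Br | intermediate
6 | 1-(3,4,5-trihydroxyphenyl)ethan-1-one | CC(=O)c1cc(O)c(O)c(O)c1 | starting material
7 | 1-[3,4,5-tris(benzyloxy)phenyl]ethan-1-one | CC(=O)c1cc(OCc2ccccc2)c(OCc2ccccc2)c(OCc2ccccc2)c1 | intermediate
8 | 3-[2-(benzyloxy)-4,6-dibromophenyl]-1-[3,4,5-tris(benzyloxy)phenyl]propan-1-one | O=C(CCc1c(OCc2ccccc2)cc(Br)cc1Br)c1cc(OCc2ccccc2)c(OCc2ccccc2)c(OCc2ccccc2)c1 | intermediate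
9 | 5-(benzyloxy)-7-bromo-2-[3,4,5-tris(benzyloxy)phenyl]-4H-chromene | Brc1cc(OCc2ccccc2)c2c(c1)OC(=CC2)c1cc(OCc3ccccc3)c(OCc3ccccc3)c(OCc3ccccc3)c1 | intermediate
10 | {(2S,3S)-5-(benzyloxy)-7-bromo-2-[3,4,5-tris(benzyloxy)phenyl]chroman-3-yl}(isopinocampheyl)borane | Brc1cc(OCc2ccccc2)c2c(c1)O[C@H](c1cc(OCc3ccccc3)c(OCc3ccccc3)c(OCc3ccccc3)c1)[C@@H]([BH][C@@H]1C[C@@H]3C[C@H]([C@H]1C)C3(C)C)C2 | intermediate
11 | (2R,3S)-5-(benzyloxy)-7-bromo-2-[3,4,5-tris(benzyloxy)phenyl]chroman-3-ol | Brc1cc(OCc2ccccc2)c2c(c1)O[C@H](c1cc(OCc3ccccc3)c(OCc3ccccc3)c(OCc3ccccc3)c1)[C@@H](O)C2 | intermediate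
12 | (2R)-5-(benzyloxy)-7-bromo-2-[3,4,5-tris(benzyloxy)phenyl]chroman-3-one | Brc1cc(OCc2ccccc2)c2c(c1)O[C@H](c1cc(OCc3ccccc3)c(OCc3ccccc3)c(OCc3ccccc3)c1)C(=O)C2 | intermediate
13 | (2R,3R)-5-(benzyloxy)-7-bromo-2-[3,4,5-tris(benzyloxy)phenyl]chroman-3-ol | Brc1cc(OCc2ccccc2)c2c(c1)O[C@H](c1cc(OCc3ccccc3)c(OCc3ccccc3)c(OCc3ccccc3)c1)[C@H](O)C2 | intermediate
14 | (2R,3R)-3,5-bis(benzyloxy)-7-bromo-2-[3,4,5-tris(benzyloxy)phenyl]chromane | Brc1cc(OCc2ccccc2)c2c(c1)O[C@H](c1cc(OCc3ccccc3)c(OCc3ccccc3)c(OCc3ccccc3)c1)[C@H](OCc1ccccc1)C2 | intermediate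
15 | 1-[3,5-dihydroxy-4-(prop-2-en-1-yloxy)phenyl]ethan-1-one | CC(=O)c1cc(O)c(OCC=C)c(O)c1 | intermediate
16 | 1-[3,5-bis(benzyloxy)-4-(prop-2-en-1-yloxy)phenyl]ethan-1-one | CC(=O)c1cc(OCc2ccccc2)c(OCC=C)c(OCc2ccccc2)c1 | intermediate
17 | 1-[3,5-bis(benzyloxy)-4-hydroxyphenyl]ethan-1-one | CC(=O)c1cc(OCc2ccccc2)c(O)c(OCc2ccccc2)c1 | intermediate
18 | 1-[3,5-bis(benzyloxy)-4-({(2R,3R)-3,5-bis(benzyloxy)-2-[3,4,5-tris(benzyloxy)phenyl]chroman-7-yl}oxy)phenyl]ethan-1-one | CC(=O)c1cc(OCc2ccccc2)c(Oc2cc(OCc3ccccc3)c3c(c2)O[C@H](c2cc(OCc4ccccc4)c(OCc4ccccc4)c(OCc4ccccc4)c2)[C@H](OCc2ccccc2)C3)c(OCc2ccccc2)c1 | intermediate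
19 | 1,3-bis(benzyloxy)-5-bromobenzene | Brc1cc(OCc2ccccc2)cc(OCc2ccccc2)c1 | starting material
20 | 2,4-bis(benzyloxy)-6-bromobenzaldehyde | O=Cc1c(Br)cc(OCc2ccccc2)cc1OCc1ccccc1 | intermediate
21 | [2,4-bis(benzyloxy)-6-bromophenyl]methanol | OCc1c(Br)cc(OCc2ccccc2)cc1OCc1ccccc1 | intermediate
22 | 1,5-bis(benzyloxy)-3-bromo-2-(bromomethyl)benzene | BrCc1c(Br)cc(OCc2ccccc2)cc1OCc1ccccc1 | intermediate
23 | 3-[2,4-bis(benzyloxy)-6-bromophenyl]-1-[3,5-bis(benzyloxy)-4-({(2R,3R)-3,5-bis(benzyloxy)-2-[3,4,5-tris(benzyloxy)phenyl]chroman-7-yl}oxy)phenyl]propan-1-one | O=C(CCc1c(Br)cc(OCc2ccccc2)cc1OCc1ccccc1)c1cc(OCc2ccccc2)c(Oc2cc(OCc3ccccc3)c3c(c2)O[C@H](c2cc(OCc4ccccc4)c(OCc4ccccc4)c(OCc4ccccc4)c2)[C@H](OCc2ccccc2)C3)c(OCc2ccccc2)c1 | intermediate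
24 | 5,7-bis(benzyloxy)-2-[3,5-bis(benzyloxy)-4-({(2R,3R)-3,5-bis(benzyloxy)-2-[3,4,5-tris(benzyloxy)phenyl]chroman-7-yl}oxy)phenyl]-4H-chromene | C(c1ccccc1)Oc1cc(OCc2ccccc2)c2c(c1)OC(=CC2)c1cc(OCc2ccccc2)c(Oc2cc(OCc3ccccc3)c3c(c2)O[C@H](c2cc(OCc4ccccc4)c(OCc4ccccc4)c(OCc4ccccc4)c2)[C@H](OCc2ccccc2)C3)c(OCc2ccccc2)c1 | intermediate
25 | {(2S,3S)-5,7-bis(benzyloxy)-2-[3,5-bis(benzyloxy)-4-({(2R,3R)-3,5-bis(benzyloxy)-2-[3,4,5-tris(benzyloxy)phenyl]chroman-7-yl}oxy)phenyl]chroman-3-yl}(isopinocampheyl)borane | C(c1ccccc1)Oc1cc(OCc2ccccc2)c2c(c1)O[C@H](c1cc(OCc3ccccc3)c(Oc3cc(OCc4ccccc4)c4c(c3)O[C@H](c3cc(OCc5ccccc5)c(OCc5ccccc5)c(OCc5ccccc5)c3)[C@H](OCc3ccccc3)C4)c(OCc3ccccc3)c1)[C@@H]([BH][C@@H]1C[C@@H]3C[C@H]([C@H]1C)C3(C)C)C2 | intermediate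
26 | (2R,3S)-5,7-bis(benzyloxy)-2-[3,5-bis(benzyloxy)-4-({(2R,3R)-3,5-bis(benzyloxy)-2-[3,4,5-tris(benzyloxy)phenyl]chroman-7-yl}oxy)phenyl]chroman-3-ol | C(c1ccccc1)Oc1cc(OCc2ccccc2)c2c(c1)O[C@H](c1cc(OCc3ccccc3)c(Oc3cc(OCc4ccccc4)c4c(c3)O[C@H](c3cc(OCc5ccccc5)c(OCc5ccccc5)c(OCc5ccccc5)c3)[C@H](OCc3ccccc3)C4)c(OCc3ccccc3)c1)[C@@H](O)C2 | intermediate
27 | (2R,3S)-2-[3,5-dihydroxy-4-({(2R,3R)-3,5-dihydroxy-2-(3,4,5-trihydroxyphenyl)chroman-7-yl}oxy)phenyl]chromane-3,5,7-triol (CNP0298095.1) | Oc1cc(O)c2c(c1)O[C@H](c1cc(O)c(Oc3cc(O)c4c(c3)O[C@H](c3cc(O)c(O)c(O)c3)[C@H](O)C4)c(O)c1)[C@@H](O)C2 | target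

**Step count and risks**

Total step count: 20. Longest linear sequence: 13 steps (steps 1–4, 6–10, 14, 18–20).

Steps most likely to fail:

1. Step 18. The enolate of the large ketone may be benzylated twice or on oxygen by the very reactive bromide, and the copper-mediated ring closure may stall so that the aryl bromide is lost by reduction. Fallback: it sets out from ketone 18 and aldehyde 20 and returns to the route at 24. A Claisen–Schmidt condensation (KOH, EtOH/THF, rt) should give the enone (E)-3-[2,4-bis(benzyloxy)-6-bromophenyl]-1-[3,5-bis(benzyloxy)-4-({(2R,3R)-3,5-bis(benzyloxy)-2-[3,4,5-tris(benzyloxy)phenyl]chroman-7-yl}oxy)phenyl]prop-2-en-1-one F1, so that C3–C4 is made as a C=C bond and over-alkylation cannot occur. Conjugate reduction of the enone with [(Ph3P)CuH]6 (aryl bromide and benzyl ethers tolerated) gives ketone 23, now isolated and purified. A separate intramolecular enolate O-arylation (CuI, 1,10-phenanthroline, Cs2CO3, DMF, 100 °C) then closes ring C to 24.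

2. Step 6. The same two failure processes (over-alkylation of the methyl ketone enolate, incomplete O-arylation with competing reaction at the para bromide) apply. Fallback: it sets out from ketone 7 and aldehyde 3 and returns at 9. Claisen–Schmidt condensation gives the enone (E)-3-[2-(benzyloxy)-4,6-dibromophenyl]-1-[3,4,5-tris(benzyloxy)phenyl]prop-2-en-1-one F2; conjugate reduction with [(Ph3P)CuH]6 gives ketone 8 as an isolated compound; copper-catalysed intramolecular enolate O-arylation (CuI, 1,10-phenanthroline, Cs2CO3, DMF) gives 9.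

3. Step 14. Exchange of the di-ortho-substituted, electron-poor phenoxide onto copper may be too slow, so that the bromide of 14 is reduced or recovered while the methyl ketone of 17 self-condenses under the basic, hot conditions. Fallback: it sets out from bromide 14 and returns at 18, replacing the Ullmann coupling by an oxidative Chan–Lam coupling at room temperature. Miyaura borylation of 14 (bis(pinacolato)diboron, PdCl2(dppf), KOAc, dioxane, 90 °C) gives the boronate (2R,3R)-3,5-bis(benzyloxy)-7-(4,4,5,5-tetramethyl-1,3,2-dioxaborolan-2-yl)-2-[3,4,5-tris(benzyloxy)phenyl]chromane F3. Cleavage of the pinacol ester (NaIO4, NH4OAc, acetone/water) gives the boronic acid {(2R,3R)-3,5-bis(benzyloxy)-2-[3,4,5-tris(benzyloxy)phenyl]chroman-7-yl}boronic acid F4. Coupling of F4 with phenol 17 (Cu(OAc)2, pyridine, 4 Å molecular sieves, CH2Cl2, air, rt), a method that tolerates 2,6-disubstituted phenols, gives 18.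

Further compounds
F1 | step 18 | (E)-3-[2,4-bis(benzyloxy)-6-bromophenyl]-1-[3,5-bis(benzyloxy)-4-({(2R,3R)-3,5-bis(benzyloxy)-2-[3,4,5-tris(benzyloxy)phenyl]chroman-7-yl}oxy)phenyl]prop-2-en-1-one | O=C(/C=C/c1c(Br)cc(OCc2ccccc2)cc1OCc1ccccc1)c1cc(OCc2ccccc2)c(Oc2cc(OCc3ccccc3)c3c(c2)O[C@H](c2cc(OCc4ccccc4)c(OCc4ccccc4)c(OCc4ccccc4)c2)[C@H](OCc2ccccc2)C3)c(OCc2ccccc2)c1
F2 | step 6 | (E)-3-[2-(benzyloxy)-4,6-dibromophenyl]-1-[3,4,5-tris(benzyloxy)phenyl]prop-2-en-1-one | O=C(/C=C/c1c(OCc2ccccc2)cc(Br)cc1Br)c1cc(OCc2ccccc2)c(OCc2ccccc2)c(OCc2ccccc2)c1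
F3 | step 14 | (2R,3R)-3,5-bis(benzyloxy)-7-(4,4,5,5-tetramethyl-1,3,2-dioxaborolan-2-yl)-2-[3,4,5-tris(benzyloxy)phenyl]chromane | CC1(C)OB(OC1(C)C)c1cc(OCc2ccccc2)c2c(c1)O[C@H](c1cc(OCc3ccccc3)c(OCc3ccccc3)c(OCc3ccccc3)c1)[C@H](OCc1ccccc1)C2
F4 | step 14 | {(2R,3R)-3,5-bis(benzyloxy)-2-[3,4,5-tris(benzyloxy)phenyl]chroman-7-yl}boronic acid | OB(O)c1cc(OCc2ccccc2)c2c(c1)O[C@H](c1cc(OCc3ccccc3)c(OCc3ccccc3)c(OCc3ccccc3)c1)[C@H](OCc1ccccc1)C2
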